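In a one-step world Z loses the same factor in every equal stretch of time, so you can count time in powers of ten. Here is what is on the board.

| setting | gamma | alder | ash |
|---|---|---|---|
| Z | 0.80 M | 0.80 M | 0.80 M |
| J | 1.1 equiv | 1.10 equiv | 1.10 equiv |
| G | 2.4 mol% | 1.2 mol% | 1.2 mol% |
| D | 8.3 mM | 8.3 mM | 8.3 mM |
| remark | run made earlier |  |  |
| time |  | 50 h | 12 h |
| volume of the second phase over the first |  | 1.0 | 1.0 |

gamma run (percent of the Z charged)

| time / h | X / % | Z / % |
|---|---|---|
| 0.250 | 4.4 | 95.5 |
| 0.500 | 9.2 | 90.8 |
| 1.00 | 17.6 | 82.6 |
| 2.00 | 32.9 | 66.8 |
| 4.00 | 55.6 | 43.9 |

(each reading ± 0.5 percentage points)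

- charges count per volume of the first phase; a concentration in a rate is the amount of a species over the volume of its own phase; every rate counts per litre of the first phase
- the earlier runs were read with a standard deviation of 0.5 percentage points
- the earlier runs hold the two phases in the same ratio of volumes as the flask asked about
- no earlier run changes the charge of G; that part of a forecast is a guess

1. which one finishes higher in amount of X, in percent of the Z charged ("neither" within 2 percentage points) (alder / ash / neither)
2. amount of X at the end, in percent of the Z charged, alder
3. amount of X at the end, in percent of the Z charged, ash

1. Read gamma through its Z. At 4.00 h Z stands at 43.9%, which is 0.358 of a power of ten, so one whole power takes 11.2 h. Call this the decade time: the time in which Z falls by one power of ten at a given concentration of catalyst. This is the pseudo-first-order picture.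

2. Now read gamma through X, a separate reading. You take X as the Z that has gone, so 55.6% of X implies 44.4% of Z and a decade time of 11.3 h. The implied Z and the Z read part by 0.5 percentage points, which is within the scatter of the readings, so X and Z balance in gamma at 4.00 h; that says nothing on whether the decade time holds constant. Gamma's Z read at 1.00 h gives 12.0 h, so the decade time is a reading that drifts, and every count with it is an estimate.

3. Gamma holds 2.4 mol% of G, while alder and ash hold 1.2 mol% on the same Z. No earlier run changes G, so it is a guess that the decade time stretches in proportion, to 22.4 h.

4. Now count. Ash gets 12 h, which is 0.536 decades, so my reckoning gives X 70.9%. Alder gets 50 h, which is 2.23 decades, so X comes to 99.4%.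

5. The forecast gives 95% for alder and 64% for ash, with alder ahead, and says: “I therefore shade the estimates down and keep the ranges wide on the low side”. Both my figures stand higher than the forecast's.

6. The flasks give >99.9% for alder and 71.2% for ash, so alder ends higher.

    G + J ⇌ L + Q (K = 21.0, k = 14.0 M⁻¹ h⁻¹)
    Z + L → X + G (k = 53.0 M⁻¹ h⁻¹)
    D + L ⇌ E, settled at all times (K = 94.0 M⁻¹)

The difference in time is the main reason the two flasks part: take away alder's extra time, stopping it at 12 h, and its X falls from >99.9% to 71.2%. Against its decade time of 22.4 h, ash's 12 h leave 29.1% of Z by the count, and the flask holds 28.8%. Now take a neighbour flask, which is ash with 0.32 M of Z. The loading is held, so the concentration of G scales by 0.400 and the decade time stretches to 55.9 h. Its 12 h then leave 61.0% of Z by the count, and that neighbour flask holds 62.2%.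

(The data were computed from invented constants, noise included.)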